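**Remarks on the chemistry.** The target has no stereocentre and no stereogenic double bond; the only stereo-element on the way is the enoate double bond of intermediate 9. Rings are lettered A to F from the 2,4,6-trihydroxyphenoxy end. 4-Fluoro-2,6-dimethoxybenzaldehyde, 4-bromo-3,5-dimethoxybenzaldehyde and 3,4,5-trimethoxyphenol are assumed to be catalogue compounds.

## Retrosynthetic overview

- The target is reached by global O-demethylation of a tetradecamethyl ether whose central ring C hydroxyl comes from a formyl group by Dakin oxidation.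
- The hexamer is cut at the C–O–D ether (Ullmann coupling at the ring C carbon flanked by OMe and the O–B ether) into an ABC bromo aldehyde and a DEF phenol. The ABC piece comes from SNAr of the AB phenol on 3-bromo-4-fluoro-2,6-dimethoxybenzaldehyde.
- The strategy rests on ring A: a phloroglucinol whose C2, the carbon between the hydroxylated C1 and C3, carries the ether oxygen to C1 of ring B. This is a triketide chain folded so that its ArO–CH2 end bonds to the carboxyl carbon. Ring A is therefore built (C2–C1 bond) from a 6-(aryloxymethyl)-4-methoxy-2-pyrone by methoxide opening and Claisen closure, after the crowded A–O–B ether has been made as a simple primary alkyl aryl ether.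
- The DEF phenol comes from 3,4,5-trimethoxyphenol by two rounds of Ullmann coupling with 4-bromo-3,5-dimethoxybenzaldehyde, each followed by Dakin oxidation.
- Ring order: rings B to F are bought as benzene building blocks; ring A is the only ring formed, in step 5.

Key step: step 5

## Route

Step 1
Reactants: 1 syringaldehyde; 2 benzyl bromide
Product: 3 4-(benzyloxy)-3,5-dimethoxybenzaldehyde
Conditions: K2CO3, DMF, 60 °C
Reagents that add atoms: none
Why: Williamson ether synthesis, in which the phenoxide of 1 displaces bromide from the benzylic carbon by SN2 while the aldehyde is inert to carbonate.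

Step 2
Reactants: 3 4-(benzyloxy)-3,5-dimethoxybenzaldehyde
Product: 5 4-(benzyloxy)-3,5-dimethoxyphenol, via aryl formate 4 (not isolated)
Conditions: mCPBA, CH2Cl2, 0 °C to rt; aq NaHCO3 wash; then K2CO3 (cat.), MeOH, rt
Reagents that add atoms: mCPBA, OOC(=O)c1cccc(Cl)c1
Why: Dakin-type Baeyer–Villiger oxidation, in which the peracid adduct of the aldehyde rearranges with migration of the electron-rich 4-alkoxyaryl group to formate 4, and methanolysis of 4 frees the phenol without touching the benzyl or methyl ethers.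

Step 3
Reactants: 6 4-methoxy-6-methyl-2H-pyran-2-one
Product: 7 6-(bromomethyl)-4-methoxy-2H-pyran-2-one
Conditions: NBS, (PhCO2)2 (cat.), CCl4, reflux
Reagents that add atoms: N-bromosuccinimide, O=C1CCC(=O)N1Br
Why: Wohl–Ziegler radical bromination, in which hydrogen abstraction from the C6 methyl group gives a radical delocalised into the pyrone diene, so the side chain and not the ring is brominated, as is established for this pyrone.

Step 4
Reactants: 5 4-(benzyloxy)-3,5-dimethoxyphenol; 7 6-(bromomethyl)-4-methoxy-2H-pyran-2-one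
Product: 8 6-{[4-(benzyloxy)-3,5-dimethoxyphenoxy]methyl}-4-methoxy-2H-pyran-2-one
Conditions: K2CO3, acetone, reflux
Reagents that add atoms: none
Why: Williamson ether synthesis, an SN2 displacement at the primary allylic-type bromide by the unhindered phenoxide of 5 under conditions too mild to open the lactone, which places the future A–O–B oxygen on an sp3 carbon with no steric penalty.

Step 5
Reactants: 8 6-{[4-(benzyloxy)-3,5-dimethoxyphenoxy]methyl}-4-methoxy-2H-pyran-2-one
Product: 11 2-[4-(benzyloxy)-3,5-dimethoxyphenoxy]-5-methoxybenzene-1,3-diol, via keto enoate 9 (not isolated), via cyclohexenedione 10 (not isolated)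
Conditions: NaOMe (3 equiv), MeOH, reflux, argon; then 1 M HCl
Reagents that add atoms: none
Why: Proposed new method: methoxide adds to the lactone carbonyl of 8 and cleaves the acyl–oxygen bond to give keto enoate 9 (chain numbered C1 ester, C2=C3(OMe), C4H2, C5 ketone, C6H2OAr), in which the ester and the keto chain stay cis on the double bond (2E by the CIP rules, since OMe outranks CH2); deprotonation at C6, acidified by both the ketone and the aryloxy group, gives an enolate whose carbon attacks the ester carbonyl and expels methoxide in a Claisen (Dieckmann-type) condensation. The closest known reactions are the base-induced conversion of 4-methoxy-6-methyl-2-pyrone into phloroglucinol monomethyl ether and the Claisen cyclisation of 3,5-dioxohexanoates to phloroglucinols; an attacking carbon that bears an aryloxy group goes beyond them. Ring A closes in a 6-(enolexo)-exo-trig mode to cyclohexenedione 10, which tautomerises to the aromatic resorcinol and is held as its phenoxide. No stereocentre is formed, and the enoate geometry is not critical because the two geometries can interconvert through the C4 dienolate. The selectivity needed is C-acylation from C6 over O-acylation and over reaction through the more stable C4 dienolate: O-attack only returns pyrone 8 reversibly and the C4 anion has no ring-forming path other than a four-membered ring, whereas the C–C closure is made irreversible by aromatisation.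

Step 6
Reactants: 11 2-[4-(benzyloxy)-3,5-dimethoxyphenoxy]-5-methoxybenzene-1,3-diol
Product: 12 2-(benzyloxy)-1,3-dimethoxy-5-(2,4,6-trimethoxyphenoxy)benzene
Conditions: MeI, K2CO3, acetone, reflux
Reagents that add atoms: iodomethane, CI
Why: Williamson O-methylation of both phenoxides of the resorcinol, where a weak base in a polar aprotic solvent favours O- over C-alkylation and no other acidic site is present.

Step 7
Reactants: 12 2-(benzyloxy)-1,3-dimethoxy-5-(2,4,6-trimethoxyphenoxy)benzene
Product: 13 2,6-dimethoxy-4-(2,4,6-trimethoxyphenoxy)phenol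
Conditions: H2 (1 atm), Pd/C, EtOAc/MeOH, rt
Reagents that add atoms: none
Why: Catalytic hydrogenolysis cleaves only the benzylic C–O bond, since diaryl ether and aryl methyl ether bonds are stable to hydrogen over palladium on carbon.

Step 8
Reactants: 14 4-fluoro-2,6-dimethoxybenzaldehyde
Product: 15 3-bromo-4-fluoro-2,6-dimethoxybenzaldehyde
Conditions: NBS (1.0 equiv), MeCN, 0 °C to rt
Reagents that add atoms: N-bromosuccinimide, O=C1CCC(=O)N1Br
Why: Electrophilic aromatic bromination, in which C3 (ortho to one methoxy group, para to the other) and the equivalent C5 are the only free ring positions, so one equivalent of NBS should give the monobromide.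

Step 9
Reactants: 13 2,6-dimethoxy-4-(2,4,6-trimethoxyphenoxy)phenol; 15 3-bromo-4-fluoro-2,6-dimethoxybenzaldehyde
Product: 16 3-bromo-4-[2,6-dimethoxy-4-(2,4,6-trimethoxyphenoxy)phenoxy]-2,6-dimethoxybenzaldehyde
Conditions: Cs2CO3, DMSO, 100 °C, argon
Reagents that add atoms: none
Why: SNAr by addition–elimination, in which the hindered phenoxide of 13 adds at C4, where the Meisenheimer anion is delocalised onto the para formyl group and fluoride leaves, while the bromine meta to the formyl group is not activated and stays.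

Step 10
Reactants: 17 3,4,5-trimethoxyphenol; 18 4-bromo-3,5-dimethoxybenzaldehyde
Product: 19 3,5-dimethoxy-4-(3,4,5-trimethoxyphenoxy)benzaldehyde
Conditions: CuI (10 mol %), picolinic acid (20 mol %), K3PO4, DMSO, 90 °C, argon
Reagents that add atoms: none
Why: Ullmann-type copper-catalysed diaryl ether coupling, in which the unhindered electron-rich phenoxide is joined at a C–Br bond whose oxidative addition to the picolinate-ligated copper phenoxide is helped by the para formyl group despite the two ortho methoxy groups.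

Step 11
Reactants: 19 3,5-dimethoxy-4-(3,4,5-trimethoxyphenoxy)benzaldehyde
Product: 21 3,5-dimethoxy-4-(3,4,5-trimethoxyphenoxy)phenol, via aryl formate 20 (not isolated)
Conditions: mCPBA, CH2Cl2, 0 °C to rt; aq NaHCO3 wash; then K2CO3 (cat.), MeOH, rt
Reagents that add atoms: mCPBA, OOC(=O)c1cccc(Cl)c1
Why: Dakin-type Baeyer–Villiger oxidation as in step 2, in which the 4-aryloxy-3,5-dimethoxyphenyl group migrates in preference to hydride and methanolysis of formate 20 gives the phenol.

Step 12
Reactants: 21 3,5-dimethoxy-4-(3,4,5-trimethoxyphenoxy)phenol; 18 4-bromo-3,5-dimethoxybenzaldehyde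
Product: 22 4-[3,5-dimethoxy-4-(3,4,5-trimethoxyphenoxy)phenoxy]-3,5-dimethoxybenzaldehyde
Conditions: CuI (10 mol %), picolinic acid (20 mol %), K3PO4, DMSO, 90 °C, argon
Reagents that add atoms: none
Why: Ullmann-type copper-catalysed diaryl ether coupling repeated as in step 10, since the phenol of 21 has the same unhindered 3,5-dimethoxy-4-aryloxy environment and the bromide is the same.

Step 13
Reactants: 22 4-[3,5-dimethoxy-4-(3,4,5-trimethoxyphenoxy)phenoxy]-3,5-dimethoxybenzaldehyde
Product: 24 4-[3,5-dimethoxy-4-(3,4,5-trimethoxyphenoxy)phenoxy]-3,5-dimethoxyphenol, via aryl formate 23 (not isolated)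
Conditions: mCPBA, CH2Cl2, 0 °C to rt; aq NaHCO3 wash; then K2CO3 (cat.), MeOH, rt
Reagents that add atoms: mCPBA, OOC(=O)c1cccc(Cl)c1
Why: Dakin-type Baeyer–Villiger oxidation as in step 11, with aryl migration to formate 23 and methanolysis to the ring D phenol.

Step 14
Reactants: 16 3-bromo-4-[2,6-dimethoxy-4-(2,4,6-trimethoxyphenoxy)phenoxy]-2,6-dimethoxybenzaldehyde; 24 4-[3,5-dimethoxy-4-(3,4,5-trimethoxyphenoxy)phenoxy]-3,5-dimethoxyphenol
Product: 25 3-{4-[3,5-dimethoxy-4-(3,4,5-trimethoxyphenoxy)phenoxy]-3,5-dimethoxyphenoxy}-4-[2,6-dimethoxy-4-(2,4,6-trimethoxyphenoxy)phenoxy]-2,6-dimethoxybenzaldehyde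
Conditions: CuI (20 mol %), picolinic acid (40 mol %), K3PO4, DMSO, 100 °C, argon
Reagents that add atoms: none
Why: Ullmann-type copper-catalysed diaryl ether coupling between the unhindered phenoxide of 24 and the bromide of 16, which is flanked by a methoxy and an aryloxy group; the picolinic acid system is chosen because it tolerates ortho substituents, the aldehyde is not enolisable, and no fluorine is left to divert the phenoxide into SNAr.

Step 15
Reactants: 25 the hexaaryl aldehyde of step 14
Product: 27 3-{4-[3,5-dimethoxy-4-(3,4,5-trimethoxyphenoxy)phenoxy]-3,5-dimethoxyphenoxy}-4-[2,6-dimethoxy-4-(2,4,6-trimethoxyphenoxy)phenoxy]-2,6-dimethoxyphenol, via aryl formate 26 (not isolated)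
Conditions: mCPBA (1.2 equiv), CH2Cl2, 0 °C; aq NaHCO3 wash; then K2CO3 (cat.), MeOH/THF, rt
Reagents that add atoms: mCPBA, OOC(=O)c1cccc(Cl)c1
Why: Dakin-type Baeyer–Villiger oxidation, in which the formyl group sits on a ring with two ortho methoxy groups and a para aryloxy group, so aryl migration should be fast at low temperature with near-stoichiometric peracid, and methanolysis of formate 26 gives the ring C phenol.

Step 16
Reactants: 27 the tetradecamethyl ether phenol of step 15
Product: 28 4-{4-[3,5-dihydroxy-4-(3,4,5-trihydroxyphenoxy)phenoxy]-3,5-dihydroxyphenoxy}-5-[2,6-dihydroxy-4-(2,4,6-trihydroxyphenoxy)phenoxy]benzene-1,2,3-triol (CNP0270681.0)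
Conditions: BBr3 (excess), CH2Cl2, −78 °C to rt, argon; then MeOH, H2O
Reagents that add atoms: none
Why: Lewis acid ether cleavage, in which BBr3 coordinates each methoxy oxygen and bromide attacks the methyl carbon by SN2, while the diaryl ether oxygens offer no sp3 carbon and survive; hydrolysis of the aryl borates should give the free pentadecaphenol.

## Compound list

1 | syringaldehyde (4-hydroxy-3,5-dimethoxybenzaldehyde) | COc1cc(C=O)cc(OC)c1O | starting material
2 | benzyl bromide | BrCc1ccccc1 | starting material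
3 | 4-(benzyloxy)-3,5-dimethoxybenzaldehyde | COc1cc(C=O)cc(OC)c1OCc1ccccc1 | intermediate
4 | 4-(benzyloxy)-3,5-dimethoxyphenyl formate | COc1cc(OC=O)cc(OC)c1OCc1ccccc1 | intermediate
5 | 4-(benzyloxy)-3,5-dimethoxyphenol | COc1cc(O)cc(OC)c1OCc1ccccc1 | intermediate
6 | 4-methoxy-6-methyl-2H-pyran-2-one | CC1=CC(OC)=CC(=O)O1 | starting material
7 | 6-(bromomethyl)-4-methoxy-2H-pyran-2-one | BrCC1=CC(OC)=CC(=O)O1 | intermediate
8 | 6-{[4-(benzyloxy)-3,5-dimethoxyphenoxy]methyl}-4-methoxy-2H-pyran-2-one | COC1=CC(=O)OC(COc2cc(OC)c(OCc3ccccc3)c(OC)c2)=C1 | intermediate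
9 | methyl (2E)-6-[4-(benzyloxy)-3,5-dimethoxyphenoxy]-3-methoxy-5-oxohex-2-enoate | COC(=O)/C=C(\CC(=O)COc1cc(OC)c(OCc2ccccc2)c(OC)c1)OC | intermediate
10 | 2-[4-(benzyloxy)-3,5-dimethoxyphenoxy]-5-methoxycyclohex-4-ene-1,3-dione | COC1=CC(=O)C(Oc2cc(OC)c(OCc3ccccc3)c(OC)c2)C(=O)C1 | intermediate
11 | 2-[4-(benzyloxy)-3,5-dimethoxyphenoxy]-5-methoxybenzene-1,3-diol | COc1cc(O)c(Oc2cc(OC)c(OCc3ccccc3)c(OC)c2)c(O)c1 | intermediate
12 | 2-(benzyloxy)-1,3-dimethoxy-5-(2,4,6-trimethoxyphenoxy)benzene | COc1cc(OC)c(Oc2cc(OC)c(OCc3ccccc3)c(OC)c2)c(OC)c1 | intermediate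
13 | 2,6-dimethoxy-4-(2,4,6-trimethoxyphenoxy)phenol | COc1cc(OC)c(Oc2cc(OC)c(O)c(OC)c2)c(OC)c1 | intermediate
14 | 4-fluoro-2,6-dimethoxybenzaldehyde | COc1cc(F)cc(OC)c1C=O | starting material
15 | 3-bromo-4-fluoro-2,6-dimethoxybenzaldehyde | COc1cc(F)c(Br)c(OC)c1C=O | intermediate
16 | 3-bromo-4-[2,6-dimethoxy-4-(2,4,6-trimethoxyphenoxy)phenoxy]-2,6-dimethoxybenzaldehyde | COc1cc(OC)c(Oc2cc(OC)c(Oc3cc(OC)c(C=O)c(OC)c3Br)c(OC)c2)c(OC)c1 | intermediate
17 | 3,4,5-trimethoxyphenol | COc1cc(O)cc(OC)c1OC | starting material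
18 | 4-bromo-3,5-dimethoxybenzaldehyde | COc1cc(C=O)cc(OC)c1Br | starting material
19 | 3,5-dimethoxy-4-(3,4,5-trimethoxyphenoxy)benzaldehyde | COc1cc(C=O)cc(OC)c1Oc1cc(OC)c(OC)c(OC)c1 | intermediate
20 | 3,5-dimethoxy-4-(3,4,5-trimethoxyphenoxy)phenyl formate | COc1cc(OC=O)cc(OC)c1Oc1cc(OC)c(OC)c(OC)c1 | intermediate
21 | 3,5-dimethoxy-4-(3,4,5-trimethoxyphenoxy)phenol | COc1cc(O)cc(OC)c1Oc1cc(OC)c(OC)c(OC)c1 | intermediate
22 | 4-[3,5-dimethoxy-4-(3,4,5-trimethoxyphenoxy)phenoxy]-3,5-dimethoxybenzaldehyde | COc1cc(C=O)cc(OC)c1Oc1cc(OC)c(Oc2cc(OC)c(OC)c(OC)c2)c(OC)c1 | intermediate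
23 | 4-[3,5-dimethoxy-4-(3,4,5-trimethoxyphenoxy)phenoxy]-3,5-dimethoxyphenyl formate | COc1cc(OC=O)cc(OC)c1Oc1cc(OC)c(Oc2cc(OC)c(OC)c(OC)c2)c(OC)c1 | intermediate
24 | 4-[3,5-dimethoxy-4-(3,4,5-trimethoxyphenoxy)phenoxy]-3,5-dimethoxyphenol | COc1cc(O)cc(OC)c1Oc1cc(OC)c(Oc2cc(OC)c(OC)c(OC)c2)c(OC)c1 | intermediate
25 | 3-{4-[3,5-dimethoxy-4-(3,4,5-trimethoxyphenoxy)phenoxy]-3,5-dimethoxyphenoxy}-4-[2,6-dimethoxy-4-(2,4,6-trimethoxyphenoxy)phenoxy]-2,6-dimethoxybenzaldehyde | COc1cc(OC)c(Oc2cc(OC)c(Oc3cc(OC)c(C=O)c(OC)c3Oc3cc(OC)c(Oc4cc(OC)c(Oc5cc(OC)c(OC)c(OC)c5)c(OC)c4)c(OC)c3)c(OC)c2)c(OC)c1 | intermediate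
26 | 3-{4-[3,5-dimethoxy-4-(3,4,5-trimethoxyphenoxy)phenoxy]-3,5-dimethoxyphenoxy}-4-[2,6-dimethoxy-4-(2,4,6-trimethoxyphenoxy)phenoxy]-2,6-dimethoxyphenyl formate | COc1cc(OC)c(Oc2cc(OC)c(Oc3cc(OC)c(OC=O)c(OC)c3Oc3cc(OC)c(Oc4cc(OC)c(Oc5cc(OC)c(OC)c(OC)c5)c(OC)c4)c(OC)c3)c(OC)c2)c(OC)c1 | intermediate
27 | 3-{4-[3,5-dimethoxy-4-(3,4,5-trimethoxyphenoxy)phenoxy]-3,5-dimethoxyphenoxy}-4-[2,6-dimethoxy-4-(2,4,6-trimethoxyphenoxy)phenoxy]-2,6-dimethoxyphenol | COc1cc(OC)c(Oc2cc(OC)c(Oc3cc(OC)c(O)c(OC)c3Oc3cc(OC)c(Oc4cc(OC)c(Oc5cc(OC)c(OC)c(OC)c5)c(OC)c4)c(OC)c3)c(OC)c2)c(OC)c1 | intermediate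
28 | 4-{4-[3,5-dihydroxy-4-(3,4,5-trihydroxyphenoxy)phenoxy]-3,5-dihydroxyphenoxy}-5-[2,6-dihydroxy-4-(2,4,6-trihydroxyphenoxy)phenoxy]benzene-1,2,3-triol (CNP0270681.0) | Oc1cc(O)c(Oc2cc(O)c(Oc3cc(O)c(O)c(O)c3Oc3cc(O)c(Oc4cc(O)c(Oc5cc(O)c(O)c(O)c5)c(O)c4)c(O)c3)c(O)c2)c(O)c1 | target

## Step count and risks

Total steps: 16. Longest linear sequence: 10 steps (steps 1, 2, 4, 5, 6, 7, 9, 14, 15, 16). The DEF branch (steps 10 to 13) and the ring C bromide (step 8) are made in parallel.

**Step 5 (Proposed new method).** After methanolysis of the lactone the chain may rest as its C4 dienolate, with the C6 carbanion formed too slowly for the Claisen closure. The material would then relactonise to 8 on work-up, or be degraded by ester cleavage when the conditions are forced. The fallback uses only known chemistry and gives up the ring construction for this ether. It sets out from 14: commercial 2,4,6-trimethoxyphenol (COc1cc(OC)c(O)c(OC)c1) is arylated with 14 by SNAr (Cs2CO3, DMSO, 100 °C) to 2,6-dimethoxy-4-(2,4,6-trimethoxyphenoxy)benzaldehyde F1. Dakin-type oxidation of F1 (mCPBA, CH2Cl2; then K2CO3 cat., MeOH) passes through 2,6-dimethoxy-4-(2,4,6-trimethoxyphenoxy)phenyl formate F2 and gives phenol 13, where the route is rejoined before step 9.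

**Step 14.** Oxidative addition at the bromide flanked by a methoxy and a bulky aryloxy group may be slow. Protodebromination of 16, oxidative decay of the phenoxide of 24, and exchange of the formyl-activated AB aryloxy group by that phenoxide could then overtake the coupling. The fallback reverses the order of the two ring C etherifications, so that the crowded ether is made next to fluorine and the last union is a metal-free SNAr. It sets out from 15, which is protected with ethylene glycol (TsOH cat., toluene, Dean–Stark) as 2-(3-bromo-4-fluoro-2,6-dimethoxyphenyl)-1,3-dioxolane F3, in which the fluorine is no longer activated. Ullmann coupling of F3 with phenol 24 (CuI, picolinic acid, K3PO4, DMSO, 100 °C) should give 2-(3-{4-[3,5-dimethoxy-4-(3,4,5-trimethoxyphenoxy)phenoxy]-3,5-dimethoxyphenoxy}-4-fluoro-2,6-dimethoxyphenyl)-1,3-dioxolane F4. Aqueous HCl in THF then frees 3-{4-[3,5-dimethoxy-4-(3,4,5-trimethoxyphenoxy)phenoxy]-3,5-dimethoxyphenoxy}-4-fluoro-2,6-dimethoxybenzaldehyde F5. SNAr of the phenoxide of 13 on F5 (Cs2CO3, DMSO, 100 °C) gives 25, where the route is rejoined before step 15; any aryloxide exchange in this last step is degenerate.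

**Step 16.** Cleavage of fourteen methyl ethers may stop at partly methylated stages, and the free pentadecaphenol may oxidise in air during work-up and chromatography. The fallback sets out from 27 and isolates the product through a stable derivative. After BBr3 treatment (CH2Cl2, then MeOH quench and evaporation) the crude polyphenol is acetylated in the same flask (Ac2O, pyridine) to the pentadecaacetate of 28 F6, which can be chromatographed and separated from under-cleaved material. Acid-catalysed methanolysis of F6 (HCl in MeOH, argon, rt) then releases 28 with only volatile by-products.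

## Further compounds

F1 | step 5 | 2,6-dimethoxy-4-(2,4,6-trimethoxyphenoxy)benzaldehyde | COc1cc(OC)c(Oc2cc(OC)c(C=O)c(OC)c2)c(OC)c1
F2 | step 5 | 2,6-dimethoxy-4-(2,4,6-trimethoxyphenoxy)phenyl formate | COc1cc(OC)c(Oc2cc(OC)c(OC=O)c(OC)c2)c(OC)c1
F3 | step 14 | 2-(3-bromo-4-fluoro-2,6-dimethoxyphenyl)-1,3-dioxolane | COc1cc(F)c(Br)c(OC)c1C1OCCO1
F4 | step 14 | 2-(3-{4-[3,5-dimethoxy-4-(3,4,5-trimethoxyphenoxy)phenoxy]-3,5-dimethoxyphenoxy}-4-fluoro-2,6-dimethoxyphenyl)-1,3-dioxolane | COc1cc(F)c(Oc2cc(OC)c(Oc3cc(OC)c(Oc4cc(OC)c(OC)c(OC)c4)c(OC)c3)c(OC)c2)c(OC)c1C1OCCO1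
F5 | step 14 | 3-{4-[3,5-dimethoxy-4-(3,4,5-trimethoxyphenoxy)phenoxy]-3,5-dimethoxyphenoxy}-4-fluoro-2,6-dimethoxybenzaldehyde | COc1cc(F)c(Oc2cc(OC)c(Oc3cc(OC)c(Oc4cc(OC)c(OC)c(OC)c4)c(OC)c3)c(OC)c2)c(OC)c1C=O
F6 | step 16 | pentadecaacetate of 28 | CC(=O)Oc1cc(OC(C)=O)c(Oc2cc(OC(C)=O)c(Oc3cc(OC(C)=O)c(OC(C)=O)c(OC(C)=O)c3Oc3cc(OC(C)=O)c(Oc4cc(OC(C)=O)c(Oc5cc(OC(C)=O)c(OC(C)=O)c(OC(C)=O)c5)c(OC(C)=O)c4)c(OC(C)=O)c3)c(OC(C)=O)c2)c(OC(C)=O)c1
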